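**Plan**

- Retrosynthesis: (a) cut the benzylic O–CO bond of the palmitate; (b) in ring B (the methyl benzoate) cut C1–C2 and C3–C4, which takes out C2 with its oxygen and C3 as a ketene acetal and leaves C1, C6, C5, C4 as C3, C4, C5, C6 of a 2-pyrone; (c) cut the pyrone C4–O bond to the ring A phenol.
- Enabling feature: ring B carries ester (C1), aryloxy (C6), H (C5) and methyl (C4) in the same order as C3–C6 of a 3-methoxycarbonyl-4-aryloxy-6-methyl-2-pyrone, and its C2 oxygen sits ortho to the ester, exactly where the acetal carbon of a ketene acetal ends up.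
- Forward: the ring A phenol (five steps from a methoxysalicylaldehyde) and a 4-chloropyrone ester (two steps from a malonate) are joined by addition–elimination at pyrone C4; ring B is then built last from the pyrone by [4+2] cycloaddition, loss of CO2 and loss of methanol.
- End game: desilylation, palmitoylation, then one BCl3 step that frees both phenols.
- Stereochemistry: the target has no stereocentre; the two bridgehead centres of the cycloadduct are transient and racemic.

Key step: step 9

**Route**

Step 1
Reactants: 1 2-hydroxy-4-methoxybenzaldehyde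
Product: 2 4-methoxy-2-(methoxymethoxy)benzaldehyde
Conditions: MOMCl, i-Pr2NEt, CH2Cl2, 0 °C to rt
Reagents that add atoms: chloromethyl methyl ether, COCCl
Why: O-alkylation of the phenol with the reactive alpha-chloro ether (MOM protection) is routine for salicylaldehydes, and the acetal later tolerates peracid, base, hydride, fluoride and heat.

Step 2
Reactants: 2 4-methoxy-2-(methoxymethoxy)benzaldehyde
Product: 4 4-methoxy-2-(methoxymethoxy)phenol, via 4-methoxy-2-(methoxymethoxy)phenyl formate 3 (not isolated)
Conditions: mCPBA, CH2Cl2, 0 °C to rt; then K2CO3 (cat.), MeOH, rt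
Reagents that add atoms: 3-chloroperoxybenzoic acid, O=C(OO)c1cccc(Cl)c1
Why: In this Baeyer–Villiger (Dakin-type) oxidation the aryl group, made electron-rich by ortho and para oxygen donors, migrates in preference to hydride, and the resulting formate is methanolysed under mild base to the phenol.

Step 3
Reactants: 4 4-methoxy-2-(methoxymethoxy)phenol
Product: 5 2-hydroxy-5-methoxy-3-(methoxymethoxy)benzaldehyde
Conditions: MgCl2, Et3N, (CH2O)n, MeCN, reflux; cold dil. HCl work-up
Reagents that add atoms: paraformaldehyde (as formaldehyde), C=O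
Why: The magnesium-phenoxide-templated ortho-formylation (Casnati–Skattebøl) delivers formaldehyde only to the single free ortho carbon (para is blocked by methoxyl), and a second formaldehyde acts as hydride acceptor to reach the aldehyde level.

Step 4
Reactants: 5 2-hydroxy-5-methoxy-3-(methoxymethoxy)benzaldehyde
Product: 6 2-(hydroxymethyl)-4-methoxy-6-(methoxymethoxy)phenol
Conditions: NaBH4, MeOH, 0 °C
Reagents that add atoms: none
Why: Borohydride reduction of the aldehyde is chemoselective because the only other functions are ethers, an acetal and a phenol.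

Step 5
Reactants: 6 2-(hydroxymethyl)-4-methoxy-6-(methoxymethoxy)phenol
Product: 7 2-({[tert-butyl(dimethyl)silyl]oxy}methyl)-4-methoxy-6-(methoxymethoxy)phenol
Conditions: TBSCl (1.05 equiv), imidazole, CH2Cl2, 0 °C
Reagents that add atoms: tert-butyl(chloro)dimethylsilane, CC(C)(C)[Si](C)(C)Cl
Why: Imidazole-mediated silylation favours the unhindered primary benzylic hydroxyl over the phenol flanked on both sides, and any aryl silyl ether formed should migrate to the neighbouring alkoxide oxygen, so the mono-ether at the CH2O position is expected.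

Step 6
Reactants: 8 dimethyl malonate, 9 diketene (4-methylideneoxetan-2-one)
Product: 11 methyl 4-hydroxy-6-methyl-2-oxo-2H-pyran-3-carboxylate, via dimethyl 2-(3-oxobutanoyl)propanedioate 10 (not isolated)
Conditions: NaH, THF, 0 °C; diketene, 0 to 50 °C; then aq. HCl
Reagents that add atoms: diketene (9), C=C1CC(=O)O1
Why: The NaH-generated malonate carbanion opens diketene at its acyl carbon (C-acetoacetylation) and the ketone enolate oxygen then closes onto a malonate ester with loss of methoxide (enol lactonisation), the classical entry to 3-alkoxycarbonyl-4-hydroxy-6-methyl-2-pyrones.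

Step 7
Reactants: 11 methyl 4-hydroxy-6-methyl-2-oxo-2H-pyran-3-carboxylate
Product: 12 methyl 4-chloro-6-methyl-2-oxo-2H-pyran-3-carboxylate
Conditions: POCl3, Et3N, MeCN, 60 °C; ice-water
Reagents that add atoms: phosphoryl chloride, O=P(Cl)(Cl)Cl
Why: Deoxychlorination of a vinylogous acid: the enol oxygen is phosphorylated and chloride then substitutes at C4 by addition–elimination, as is routine for 4-hydroxy-2-pyrones and 4-hydroxycoumarin-3-carboxylates.

Step 8
Reactants: 7 ring A phenol (silyl ether), 12 methyl 4-chloro-6-methyl-2-oxo-2H-pyran-3-carboxylate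
Product: 13 methyl 4-[2-({[tert-butyl(dimethyl)silyl]oxy}methyl)-4-methoxy-6-(methoxymethoxy)phenoxy]-6-methyl-2-oxo-2H-pyran-3-carboxylate
Conditions: K2CO3, anhydrous acetone, 0 °C to rt
Reagents that add atoms: methyl 4-chloro-6-methyl-2-oxo-2H-pyran-3-carboxylate (12), COC(=O)c1c(Cl)cc(C)oc1=O
Why: Addition–elimination of the phenoxide at C4 of the vinylogous acid chloride (vinylogous acyl substitution), which is activated by both the lactone and the ester carbonyl, should tolerate the two ortho substituents of the nucleophile far better than a coupling at a benzenoid carbon.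

Step 9
Reactants: 13 4-aryloxy-3-methoxycarbonyl-6-methyl-2-pyrone, 14 1,1-dimethoxyethene
Product: 17 methyl 2-[2-({[tert-butyl(dimethyl)silyl]oxy}methyl)-4-methoxy-6-(methoxymethoxy)phenoxy]-6-methoxy-4-methylbenzoate, via 2-oxabicyclo[2.2.2]octenone cycloadduct 15 (not isolated), via 6,6-dimethoxycyclohexa-1,3-diene 16 (not isolated)
Conditions: 1,1-dimethoxyethene (5 equiv), toluene, sealed tube, 120 °C
Reagents that add atoms: 1,1-dimethoxyethene (14), C=C(OC)OC
Why: The nucleophilic CH2 terminus of the ketene acetal attacks pyrone C6, the delta carbon of the doubly acceptor-substituted dienoate, and the acetal carbon then bonds to the ester-bearing C3 in a strongly asynchronous inverse-electron-demand [4+2] cycloaddition that gives bridged lactone 15. Cycloreversion expels CO2 to give diene 16 and 1,2-elimination of methanol aromatises it, so ring B is closed by an intermolecular 4+2 union of the pyrone C3–C6 diene with the two ketene acetal carbons followed by two eliminations. The closest known reaction is the thermal benzannulation of 3-methoxycarbonyl-2-pyrones with 1,1-dimethoxyethene to salicylate methyl ethers. The two bridgehead centres of 15 form as a racemate and vanish on aromatisation, so no stereocontrol is needed. The step needs regioselectivity (oxygen ortho to the ester), which the polarisation of the diene by the C3 ester and the lactone carbonyl secures, and site selectivity against addition–elimination at C4, which the donor aryloxy group and its two ortho substituents favour by deactivating and shielding C4; the excess acetal also traps the methanol released.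

Step 10
Reactants: 17 silyl ether benzoate
Product: 18 methyl 2-[2-(hydroxymethyl)-4-methoxy-6-(methoxymethoxy)phenoxy]-6-methoxy-4-methylbenzoate
Conditions: HF·pyridine, pyridine, THF, 0 °C to rt
Reagents that add atoms: none
Why: Fluoride-driven cleavage of the primary silyl ether (HF·pyridine desilylation) runs under slightly acidic buffered conditions, so no alkoxide forms that could lactonise onto the ring B ester to an 8-membered ring, and the MOM acetal is untouched.

Step 11
Reactants: 18 benzylic alcohol, 19 hexadecanoyl chloride (palmitoyl chloride)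
Product: 20 {5-methoxy-2-[3-methoxy-2-(methoxycarbonyl)-5-methylphenoxy]-3-(methoxymethoxy)phenyl}methyl hexadecanoate
Conditions: palmitoyl chloride, Et3N, DMAP (cat.), CH2Cl2, 0 °C
Reagents that add atoms: hexadecanoyl chloride (19), CCCCCCCCCCCCCCCC(=O)Cl
Why: DMAP-catalysed acylation (esterification) of the primary benzylic alcohol with the acid chloride is unambiguous because both phenolic oxygens are still masked as ethers.

Step 12
Reactants: 20 palmitate with methyl ether and MOM ether
Product: 21 [3-hydroxy-2-(3-hydroxy-2-methoxycarbonyl-5-methylphenoxy)-5-methoxyphenyl]methyl hexadecanoate (betaethrin E)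
Conditions: BCl3 (3 equiv), CH2Cl2, −78 to 0 °C; then H2O, 0 °C
Reagents that add atoms: none
Why: Chelation-controlled Lewis acid ether cleavage: BCl3 bound between the ester carbonyl and the ortho methoxyl delivers chloride to that methyl group only, the MOM acetal is cleaved faster still, and the unchelated ring A methyl ether, the methyl ester and the palmitate are expected to survive at or below 0 °C.

**Compound list**

1 | 2-hydroxy-4-methoxybenzaldehyde | COc1ccc(C=O)c(O)c1 | starting material
2 | 4-methoxy-2-(methoxymethoxy)benzaldehyde | COCOc1cc(OC)ccc1C=O | intermediate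
3 | 4-methoxy-2-(methoxymethoxy)phenyl formate (formed in the flask, not isolated) | COCOc1cc(OC)ccc1OC=O | intermediate
4 | 4-methoxy-2-(methoxymethoxy)phenol | COCOc1cc(OC)ccc1O | intermediate
5 | 2-hydroxy-5-methoxy-3-(methoxymethoxy)benzaldehyde | COCOc1cc(OC)cc(C=O)c1O | intermediate
6 | 2-(hydroxymethyl)-4-methoxy-6-(methoxymethoxy)phenol | COCOc1cc(OC)cc(CO)c1O | intermediate
7 | 2-({[tert-butyl(dimethyl)silyl]oxy}methyl)-4-methoxy-6-(methoxymethoxy)phenol | COCOc1cc(OC)cc(CO[Si](C)(C)C(C)(C)C)c1O | intermediate
8 | dimethyl malonate | COC(=O)CC(=O)OC | starting material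
9 | diketene (4-methylideneoxetan-2-one) | C=C1CC(=O)O1 | starting material
10 | dimethyl 2-(3-oxobutanoyl)propanedioate (present as its sodium enolate, not isolated) | COC(=O)C(C(=O)CC(C)=O)C(=O)OC | intermediate
11 | methyl 4-hydroxy-6-methyl-2-oxo-2H-pyran-3-carboxylate | COC(=O)c1c(O)cc(C)oc1=O | intermediate
12 | methyl 4-chloro-6-methyl-2-oxo-2H-pyran-3-carboxylate | COC(=O)c1c(Cl)cc(C)oc1=O | intermediate
13 | methyl 4-[2-({[tert-butyl(dimethyl)silyl]oxy}methyl)-4-methoxy-6-(methoxymethoxy)phenoxy]-6-methyl-2-oxo-2H-pyran-3-carboxylate | COC(=O)c1c(Oc2c(OCOC)cc(OC)cc2CO[Si](C)(C)C(C)(C)C)cc(C)oc1=O | intermediate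
14 | 1,1-dimethoxyethene | C=C(OC)OC | starting material
15 | methyl 5-[2-({[tert-butyl(dimethyl)silyl]oxy}methyl)-4-methoxy-6-(methoxymethoxy)phenoxy]-8,8-dimethoxy-1-methyl-3-oxo-2-oxabicyclo[2.2.2]oct-5-ene-4-carboxylate (racemic, one enantiomer drawn; not isolated) | C[C@]12OC(=O)[C@](C(=O)OC)(C(Oc3c(OCOC)cc(OC)cc3CO[Si](C)(C)C(C)(C)C)=C1)C(OC)(OC)C2 | intermediate
16 | methyl 2-[2-({[tert-butyl(dimethyl)silyl]oxy}methyl)-4-methoxy-6-(methoxymethoxy)phenoxy]-6,6-dimethoxy-4-methylcyclohexa-1,3-diene-1-carboxylate (not isolated) | COC(=O)C1=C(Oc2c(OCOC)cc(OC)cc2CO[Si](C)(C)C(C)(C)C)C=C(C)CC1(OC)OC | intermediate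
17 | methyl 2-[2-({[tert-butyl(dimethyl)silyl]oxy}methyl)-4-methoxy-6-(methoxymethoxy)phenoxy]-6-methoxy-4-methylbenzoate | COC(=O)c1c(OC)cc(C)cc1Oc1c(OCOC)cc(OC)cc1CO[Si](C)(C)C(C)(C)C | intermediate
18 | methyl 2-[2-(hydroxymethyl)-4-methoxy-6-(methoxymethoxy)phenoxy]-6-methoxy-4-methylbenzoate | COC(=O)c1c(OC)cc(C)cc1Oc1c(OCOC)cc(OC)cc1CO | intermediate
19 | hexadecanoyl chloride (palmitoyl chloride) | CCCCCCCCCCCCCCCC(=O)Cl | starting material
20 | {5-methoxy-2-[3-methoxy-2-(methoxycarbonyl)-5-methylphenoxy]-3-(methoxymethoxy)phenyl}methyl hexadecanoate | CCCCCCCCCCCCCCCC(=O)OCc1cc(OC)cc(OCOC)c1Oc1cc(C)cc(OC)c1C(=O)OC | intermediate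
21 | [3-hydroxy-2-(3-hydroxy-2-methoxycarbonyl-5-methylphenoxy)-5-methoxyphenyl]methyl hexadecanoate (betaethrin E) | CCCCCCCCCCCCCCCC(=O)OCc1cc(OC)cc(O)c1Oc1cc(C)cc(O)c1C(=O)OC | target

**Step count and risks**

Total step count: 12. Longest linear sequence: 10 steps (steps 1 to 5 and 8 to 12, from 2-hydroxy-4-methoxybenzaldehyde); the pyrone branch (steps 6 and 7) joins at step 8.

Steps most likely to fail:

1. Step 9. The cycloaddition may be too slow, because the aryloxy donor at C4 makes the diene less electron-poor and the 6-methyl group hinders the first bond formation. Oligomerisation of the ketene acetal, or addition–elimination at C4 with loss of the ring A phenoxide, could then take over. The fallback brings ring B in preformed and sets out from phenol 7. Lithiation of 1-fluoro-3-methoxy-5-methylbenzene between fluorine and methoxyl (n-BuLi, THF, −78 °C) and a DMF quench should give 2-fluoro-6-methoxy-4-methylbenzaldehyde F1. Nucleophilic aromatic substitution of its fluoride by the phenoxide of 7 (K2CO3, DMF, 90 °C) should give 2-[2-({[tert-butyl(dimethyl)silyl]oxy}methyl)-4-methoxy-6-(methoxymethoxy)phenoxy]-6-methoxy-4-methylbenzaldehyde F2. Pinnick oxidation (NaClO2, NaH2PO4, 2-methylbut-2-ene, t-BuOH/H2O) should give 2-[2-({[tert-butyl(dimethyl)silyl]oxy}methyl)-4-methoxy-6-(methoxymethoxy)phenoxy]-6-methoxy-4-methylbenzoic acid F3, and methylation (MeI, K2CO3, DMF) comes back to the route at 17.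

2. Step 12. The Lewis acid may ionise the benzylic palmitate, or deliver chloride to the benzylic carbon, before the chelated methyl ether is fully cleaved, so that the ester is lost or the demethylation stays incomplete. The fallback removes the ethers before the ester exists and sets out from alcohol 18. Oxidation with MnO2 (CH2Cl2, rt) should give methyl 2-[2-formyl-4-methoxy-6-(methoxymethoxy)phenoxy]-6-methoxy-4-methylbenzoate F4, which has no ionisable benzylic oxygen. BCl3 (CH2Cl2, −78 to 0 °C) should then cleave the chelated methyl ether and the MOM group to give methyl 2-(2-formyl-6-hydroxy-4-methoxyphenoxy)-6-hydroxy-4-methylbenzoate F5. NaBH4 (MeOH, 0 °C) should reduce only the aldehyde to give methyl 2-hydroxy-6-[2-hydroxy-6-(hydroxymethyl)-4-methoxyphenoxy]-4-methylbenzoate F6. Lipase-catalysed transesterification (immobilised Candida antarctica lipase B, vinyl palmitate, t-BuOMe, 40 °C) should acylate the primary alcohol and leave both phenols alone, which comes back to the route at the target 21.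

3. Step 3. Chelation of magnesium by the neighbouring acetal oxygens may slow delivery of formaldehyde to the ortho carbon, or the Lewis acidic salt may strip the MOM group at reflux, giving low conversion or a catechol. The fallback sets out from phenol 4 and installs the carbon directly at the alcohol level. Base-mediated ortho-hydroxymethylation (Lederer–Manasse; aqueous formaldehyde, NaOH, rt) can only occur at the single free ortho position because para is blocked, and it comes back to the route at diol 6, bypassing steps 3 and 4; it makes no new compound (F0).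

**Further compounds**

F1 | step 9 | 2-fluoro-6-methoxy-4-methylbenzaldehyde | COc1cc(C)cc(F)c1C=O
F2 | step 9 | 2-[2-({[tert-butyl(dimethyl)silyl]oxy}methyl)-4-methoxy-6-(methoxymethoxy)phenoxy]-6-methoxy-4-methylbenzaldehyde | COCOc1cc(OC)cc(CO[Si](C)(C)C(C)(C)C)c1Oc1cc(C)cc(OC)c1C=O
F3 | step 9 | 2-[2-({[tert-butyl(dimethyl)silyl]oxy}methyl)-4-methoxy-6-(methoxymethoxy)phenoxy]-6-methoxy-4-methylbenzoic acid | COCOc1cc(OC)cc(CO[Si](C)(C)C(C)(C)C)c1Oc1cc(C)cc(OC)c1C(=O)O
F4 | step 12 | methyl 2-[2-formyl-4-methoxy-6-(methoxymethoxy)phenoxy]-6-methoxy-4-methylbenzoate | COC(=O)c1c(OC)cc(C)cc1Oc1c(OCOC)cc(OC)cc1C=O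
F5 | step 12 | methyl 2-(2-formyl-6-hydroxy-4-methoxyphenoxy)-6-hydroxy-4-methylbenzoate | COC(=O)c1c(O)cc(C)cc1Oc1c(O)cc(OC)cc1C=O
F6 | step 12 | methyl 2-hydroxy-6-[2-hydroxy-6-(hydroxymethyl)-4-methoxyphenoxy]-4-methylbenzoate | COC(=O)c1c(O)cc(C)cc1Oc1c(O)cc(OC)cc1CO
F0 | step 3 | none | none
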